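**Retrosynthetic overview** (gibberellane numbering: ring A = C1–C5, C10; ring B = C5, C6, C8, C9, C10; ring C = C8, C9, C11–C14; ring D = C8, C13–C16)
1. Enabling feature: C8 is quaternary and carries two ring D methylenes (C14, C15), while the neighbouring ring D atoms C13 (bridgehead O) and C16 (exocyclic C17) are the O-substituted C=C of a 1,1-disubstituted allene. Ring D is therefore the three-carbon unit C14–C8–C15 of a C8 spiro-cyclobutanone (carbonyl expelled as CO) plus the two-carbon unit C13=C16 of an allene tethered through C9–C11–C12.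
2. Target ⇐ global desilylation ⇐ rhodium-catalysed decarbonylative (4+2−1) coupling that closes rings C and D of the bicyclo[3.2.1]octane at once (C14–C13 and C15–C16).
3. The allene ⇐ gold-catalysed 1,3-carbonate shift of a propargylic carbonate. The ring A lactone and 3β-OH ⇐ acid-triggered transfer of a 7-oxanorbornene ether bridge onto the C19 ester, then SN2′ selenation and [2,3] shift.
4. Rings A and B together ⇐ intramolecular furan Diels–Alder reaction of a (Z)-keto-enoate tethered through the cyclobutane (C10, C5, C4, C3 relayed from C9).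
5. C9 ⇐ organocatalytic Mukaiyama–Michael addition; C12 ⇐ catalytic asymmetric alkynylation. Ring order: cyclobutane (bought) → A + B → lactone → C + D.

Key step: step 15

Assumption: α is the face of the C19→C10 lactone, and the target is the 12α-hydroxy derivative of gibberellic acid. The enol ether geometry in 14 and the carbinol configuration in 10 have no consequence and are left open in their SMILES.

**Step 1**
Reactants: 1 methyl 3,3-dimethoxycyclobutane-1-carboxylate
Product: 2 O-TBS ketene acetal of 1
Conditions: LDA, THF, −78 °C; then TBSCl, DMPU, −78 °C to rt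
Reagents that add atoms: tert-butyldimethylsilyl chloride, CC(C)(C)[Si](C)(C)Cl
Why: Deprotonation and O-silylation of the ester enolate (silyl ketene acetal formation); the ring is symmetric, so no alkene geometry arises.

**Step 2**
Reactants: 2 O-TBS ketene acetal; 3 (E)-3-(furan-2-yl)prop-2-enal
Product: 4 (R)-aldehyde ester
Conditions: (2S,5S)-5-benzyl-2-tert-butyl-3-methylimidazolidin-4-one·CF3CO2H (20 mol %), CH2Cl2/H2O, −55 °C
Reagents that add atoms: none
Why: Organocatalytic Mukaiyama–Michael addition: the enal reacts as its iminium ion, whose benzyl group shields one face of the β-carbon, so the ketene acetal should add to the open face and set C9 as R while forming the non-stereogenic quaternary C8; iminium activation enforces 1,4- over 1,2-addition.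

**Step 3**
Reactants: 4 (R)-aldehyde ester; 5 tert-butyldimethyl(prop-2-yn-1-yloxy)silane
Product: 6 (12S)-propargylic alcohol
Conditions: ProPhenol ligand (20 mol %, the enantiomer that gives the S carbinol), Me2Zn, Ph3P=O (40 mol %), toluene, 0 °C
Reagents that add atoms: none
Why: Catalytic asymmetric alkynylation of an aldehyde by a zinc acetylide on a dinuclear zinc–ProPhenol catalyst; the ligand (reagent control) sets C12 as S, and the remote C9 centre should have little influence.

**Step 4**
Reactants: 6 (12S)-propargylic alcohol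
Product: 7 12-O-TBDPS ether
Conditions: TBDPSCl, imidazole, DMAP (cat.), DMF, rt
Reagents that add atoms: tert-butyldiphenylsilyl chloride, CC(C)(C)[Si](Cl)(c1ccccc1)c1ccccc1
Why: Silyl ether formation; the acid-stable TBDPS group is chosen to survive step 9.

**Step 5**
Reactants: 7 12-O-TBDPS ether
Product: 8 cyclobutanecarbaldehyde
Conditions: DIBAL-H (1.2 equiv), CH2Cl2, −78 °C; MeOH, then aqueous sodium potassium tartrate
Reagents that add atoms: none
Why: Half-reduction of an α-quaternary ester: the neopentyl tetrahedral aluminate is stable at −78 °C and should release the aldehyde only on work-up.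

**Step 6**
Reactants: 8 cyclobutanecarbaldehyde; 9 methyl propiolate
Product: 11 ynone ester, via propargylic alcohol 10 (not isolated)
Conditions: 9, LiHMDS, THF, −78 °C; aq. NH4Cl; crude 10 then DMP (1,1,1-triacetoxy-1,1-dihydro-1,2-benziodoxol-3(1H)-one), NaHCO3, CH2Cl2, 0 °C
Reagents that add atoms: none
Why: 1,2-Addition of lithium methyl propiolate to the aldehyde, then hypervalent-iodine oxidation of the crude carbinol epimers; the stereocentre of 10 is erased in 11, which is used at once because the ynone itself can add to the furan.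

**Step 7**
Reactants: 11 ynone ester
Product: 13 oxa-bridged tricyclic ketone, via (Z)-keto-enoate 12 (not isolated)
Conditions: Me2CuLi (from MeLi and CuI), THF, −78 °C; NH4Cl quench at −78 °C; then toluene, rt to 40 °C
Reagents that add atoms: lithium dimethylcuprate, [Li+].C[Cu-]C
Why: Syn conjugate addition of the cuprate β to the ketone (as with acetylenedicarboxylates) and cold protonation should leave acyl and ester cis (Z); the doubly activated dienophile then undergoes intramolecular furan Diels–Alder addition through the only unstrained exo-tether array with the C9 side chain syn to the oxygen bridge (away from furan H-3), which sets C10, C5 (H endo), C4 (ester exo, methyl endo) and C3 from C9.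

**Step 8**
Reactants: 13 oxa-bridged tricyclic ketone
Product: 14 methoxymethylidene enol ether
Conditions: (methoxymethyl)triphenylphosphonium chloride, KHMDS, THF, 0 °C to rt
Reagents that add atoms: (methoxymethyl)triphenylphosphonium chloride, COC[P+](c1ccccc1)(c1ccccc1)c1ccccc1.[Cl-]
Why: Wittig methoxymethylenation of the ring B ketone installs C7 as an enol ether; the non-enolisable C19 ester and the strain-locked C5 centre should tolerate the ylide.

**Step 9**
Reactants: 14 methoxymethylidene enol ether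
Product: 15 3α-hydroxy lactone aldehyde
Conditions: TsOH·H2O (0.2 equiv), acetone/H2O 10:1, rt to 40 °C
Reagents that add atoms: water, O
Why: Acid should ionise the strained tertiary allylic C10–O bond of the oxanorbornene and the α-oriented C19 ester carbonyl should trap the allyl cation at C10 on the same face (γ-lactonisation with loss of methanol, retention at C10), leaving the former furan oxygen on C3 as the 3α-alcohol; the enol ether, ketal and primary silyl ether hydrolyse and the 6-formyl group equilibrates by enolisation to the isomer trans to C4.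

**Step 10**
Reactants: 15 3α-hydroxy lactone aldehyde
Product: 16 C17 2-(trimethylsilyl)ethyl carbonate
Conditions: 4-nitrophenyl 2-(trimethylsilyl)ethyl carbonate, Et3N, DMAP (cat.), CH2Cl2, 0 °C to rt
Reagents that add atoms: 4-nitrophenyl 2-(trimethylsilyl)ethyl carbonate, C[Si](C)(C)CCOC(=O)Oc1ccc(cc1)[N+](=O)[O-]
Why: Carbonate formation at the unhindered primary propargylic alcohol; the neopentyl-type 3α-alcohol should not compete.

**Step 11**
Reactants: 16 C17 2-(trimethylsilyl)ethyl carbonate
Product: 18 3β-hydroxy lactone aldehyde, via 1β-phenylselenide 17 (not isolated)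
Conditions: N-(phenylseleno)phthalimide, PBu3, THF, 0 °C to rt; then NaIO4, NaHCO3, pyridine, THF/MeOH/H2O, 0 °C to rt
Reagents that add atoms: sodium periodate, [Na+].[O-]I(=O)(=O)=O
Why: Phosphine activation of the 3α-alcohol and anti SN2′ attack of phenylselenide at C1 from the open β face (C3 is neopentyl, the α face is covered by the lactone) should give 17, whose selenoxide undergoes the suprafacial [2,3]-sigmatropic shift that delivers oxygen to the β face of C3: net inversion to the 3β-alcohol with the C1=C2 alkene restored.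

**Step 12**
Reactants: 18 3β-hydroxy lactone aldehyde
Product: 19 C7 carboxylic acid
Conditions: NaClO2, NaH2PO4, 2-methyl-2-butene, t-BuOH/H2O, 0 °C to rt
Reagents that add atoms: sodium chlorite, [Na+].[O-]Cl=O
Why: Pinnick oxidation of the aldehyde; hypochlorite is scavenged, so alkene, alkyne and allylic alcohol should stay untouched.

**Step 13**
Reactants: 19 C7 carboxylic acid
Product: 20 3-O-TBS ether TBS ester
Conditions: TBSOTf (2.4 equiv), 2,6-lutidine, CH2Cl2, −78 to −20 °C
Reagents that add atoms: tert-butyldimethylsilyl triflate, CC(C)(C)[Si](C)(C)OS(=O)(=O)C(F)(F)F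
Why: Silylation of the hindered 3β-alcohol and of the acid masks both protic groups for the two metal-catalysed steps.

**Step 14**
Reactants: 20 3-O-TBS ether TBS ester
Product: 21 allenyl carbonate
Conditions: Ph3PAuNTf2 (2 mol %), CH2Cl2, rt
Reagents that add atoms: none
Why: Gold-catalysed 1,3-acyloxy shift ([3,3] rearrangement) of a propargylic carbonate: 6-endo attack of the carbonyl oxygen on the activated internal alkyne moves the oxygen to C13 and gives the 1,1-disubstituted allene C13=C16=C17; the silyl ether at C12 cannot migrate.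

**Step 15**
Reactants: 21 allenyl carbonate
Product: 22 fully protected 12α-hydroxygibberellic acid
Conditions: [Rh(CO)2Cl]2 (5 mol %), P(C6F5)3 (20 mol %), 1,4-dioxane, 130 °C, slow argon sweep
Reagents that add atoms: none
Why: Proposed new method: monovalent rhodium inserts into a C(acyl)–CH2 bond of the strained cyclobutanone, CO is extruded to give a spiro rhodacyclobutane (C14–Rh–C15), the tethered allene inserts through its oxygen-bearing C13=C16 bond (C14–C13 formed, rhodium on sp2 C16) and C(sp2)–C(sp3) reductive elimination forms C15–C16; the closest known reaction type is the rhodium-catalysed decarbonylative (4+2−1) coupling of 3,3-disubstituted cyclobutanones with tethered olefins to bridged cyclopentanes, together with the known (4+2) and (4+1) couplings of cyclobutanones with allenes, and the extension is to a 1-acyloxyallene on an all-carbon tether. Ring C closes in the 6-exo sense (C13 attacked, C16 outside the ring) and ring D closes as the five-membered ring by reductive elimination from the six-membered rhodacycle. C8 and C13 are set together: the tether leaves C9 on the α face of ring B, which is held rigid by its trans fusion to the lactone-bridged ring A, so only the α methylene should reach C13 (cis-hydrindane-like array; the β methylene would need an impossible twist about C8–C9), and C13 is then fixed by the one-carbon bridge. The step needs chemoselective C–C activation (ring strain of the cyclobutanone; the electron-poor phosphine should disfavour ionisation of the allylic lactone), decarbonylation before insertion (electron-poor ligand, high temperature, CO swept out) and insertion of the internal rather than the terminal allene bond (the terminal mode would demand a bridgehead alkene). The 12α silyl ether is axial in the closing chair but its silicon points outward, and the expected side products (spiro-cyclopropane from direct reductive elimination, non-decarbonylated bridged ketone) should be separable.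

**Step 16**
Reactants: 22 fully protected 12α-hydroxygibberellic acid
Product: 23 12α-hydroxygibberellic acid (the target gibberellin)
Conditions: TBAF, AcOH (buffer), THF, 0 to 40 °C; work-up at pH 3
Reagents that add atoms: none
Why: Fluoride cleaves the three silyl groups and fragments the 2-(trimethylsilyl)ethyl carbonate (ethene and CO2 lost) to free the bridgehead alcohol; the acetic acid buffer should protect the base-sensitive allylic lactone and 3β-alcohol.

**Compound list**
1 | methyl 3,3-dimethoxycyclobutane-1-carboxylate | COC(=O)C1CC(OC)(OC)C1 | starting material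
2 | tert-butyl[(3,3-dimethoxycyclobutylidene)(methoxy)methoxy]dimethylsilane | COC(O[Si](C)(C)C(C)(C)C)=C1CC(OC)(OC)C1 | intermediate
3 | (E)-3-(furan-2-yl)prop-2-enal | O=C/C=C/c1ccco1 | starting material
4 | methyl 1-[(1R)-1-(furan-2-yl)-3-oxopropyl]-3,3-dimethoxycyclobutane-1-carboxylate | COC(=O)C1([C@@H](CC=O)c2ccco2)CC(OC)(OC)C1 | intermediate
5 | tert-butyldimethyl(prop-2-yn-1-yloxy)silane | C#CCO[Si](C)(C)C(C)(C)C | starting material
6 | methyl 1-[(1R,3S)-6-(tert-butyldimethylsilyloxy)-1-(furan-2-yl)-3-hydroxyhex-4-yn-1-yl]-3,3-dimethoxycyclobutane-1-carboxylate | COC(=O)C1([C@@H](C[C@H](O)C#CCO[Si](C)(C)C(C)(C)C)c2ccco2)CC(OC)(OC)C1 | intermediate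
7 | methyl 1-[(1R,3S)-6-(tert-butyldimethylsilyloxy)-3-(tert-butyldiphenylsilyloxy)-1-(furan-2-yl)hex-4-yn-1-yl]-3,3-dimethoxycyclobutane-1-carboxylate | COC(=O)C1([C@@H](C[C@H](O[Si](c3ccccc3)(c3ccccc3)C(C)(C)C)C#CCO[Si](C)(C)C(C)(C)C)c2ccco2)CC(OC)(OC)C1 | intermediate
8 | 1-[(1R,3S)-6-(tert-butyldimethylsilyloxy)-3-(tert-butyldiphenylsilyloxy)-1-(furan-2-yl)hex-4-yn-1-yl]-3,3-dimethoxycyclobutane-1-carbaldehyde | O=CC1([C@@H](C[C@H](O[Si](c3ccccc3)(c3ccccc3)C(C)(C)C)C#CCO[Si](C)(C)C(C)(C)C)c2ccco2)CC(OC)(OC)C1 | intermediate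
9 | methyl propiolate | C#CC(=O)OC | starting material
10 | methyl 4-hydroxy-4-{1-[(1R,3S)-side chain of 8]-3,3-dimethoxycyclobutyl}but-2-ynoate (both carbinol epimers) | COC(=O)C#CC(O)C1([C@@H](C[C@H](O[Si](c3ccccc3)(c3ccccc3)C(C)(C)C)C#CCO[Si](C)(C)C(C)(C)C)c2ccco2)CC(OC)(OC)C1 | intermediate
11 | methyl 4-oxo-4-{1-[(1R,3S)-side chain of 8]-3,3-dimethoxycyclobutyl}but-2-ynoate | COC(=O)C#CC(=O)C1([C@@H](C[C@H](O[Si](c3ccccc3)(c3ccccc3)C(C)(C)C)C#CCO[Si](C)(C)C(C)(C)C)c2ccco2)CC(OC)(OC)C1 | intermediate
12 | methyl (2Z)-2-methyl-4-oxo-4-{1-[(1R,3S)-side chain of 8]-3,3-dimethoxycyclobutyl}but-2-enoate | COC(=O)/C(C)=C\C(=O)C1([C@@H](C[C@H](O[Si](c3ccccc3)(c3ccccc3)C(C)(C)C)C#CCO[Si](C)(C)C(C)(C)C)c2ccco2)CC(OC)(OC)C1 | intermediate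
13 | Diels–Alder adduct: ring A as 3α,10α-epoxy (7-oxanorbornene) with C1=C2, 4β-methyl, 4α-CO2Me, 5β-H; ring B 6-ketone; C8 spiro-fused 3,3-dimethoxycyclobutane; 9β-H; 9α chain CH2–(12S)-CH(OTBDPS)–C≡C–CH2OTBS | COC(=O)[C@]1(C)[C@H]2C=C[C@]3(O2)[C@@H]1C(=O)C4(CC(OC)(OC)C4)[C@H]3C[C@H](O[Si](c5ccccc5)(c5ccccc5)C(C)(C)C)C#CCO[Si](C)(C)C(C)(C)C | intermediate
14 | 6-(methoxymethylidene) analogue of 13 (E/Z mixture) | COC(=O)[C@]1(C)[C@H]2C=C[C@]3(O2)[C@@H]1C(=COC)C4(CC(OC)(OC)C4)[C@H]3C[C@H](O[Si](c5ccccc5)(c5ccccc5)C(C)(C)C)C#CCO[Si](C)(C)C(C)(C)C | intermediate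
15 | 19,10α-lactone with C1=C2, 3α-OH, 4β-methyl, 5β-H, 6β-formyl (6α-H), C8 spiro-cyclobutan-3-one, 9β-H, 9α chain CH2–(12S)-CH(OTBDPS)–C≡C–CH2OH | OCC#C[C@@H](O[Si](c1ccccc1)(c1ccccc1)C(C)(C)C)C[C@H]5[C@@]67C=C[C@@H](O)[C@@](C)(C(=O)O6)[C@H]7[C@H](C=O)C58CC(=O)C8 | intermediate
16 | C17 2-(trimethylsilyl)ethyl carbonate of 15 | C[Si](C)(C)CCOC(=O)OCC#C[C@@H](O[Si](c1ccccc1)(c1ccccc1)C(C)(C)C)C[C@H]5[C@@]67C=C[C@@H](O)[C@@](C)(C(=O)O6)[C@H]7[C@H](C=O)C58CC(=O)C8 | intermediate
17 | 1β-(phenylselanyl) C2=C3 isomer of 16 (3-oxygen removed) | C[Si](C)(C)CCOC(=O)OCC#C[C@@H](O[Si](c1ccccc1)(c1ccccc1)C(C)(C)C)C[C@H]5[C@@]67[C@H]([Se]c1ccccc1)C=C[C@@](C)(C(=O)O6)[C@H]7[C@H](C=O)C58CC(=O)C8 | intermediate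
18 | 3β-hydroxy epimer of 16 (C1=C2, 19,10α-lactone) | C[Si](C)(C)CCOC(=O)OCC#C[C@@H](O[Si](c1ccccc1)(c1ccccc1)C(C)(C)C)C[C@H]5[C@@]67C=C[C@H](O)[C@@](C)(C(=O)O6)[C@H]7[C@H](C=O)C58CC(=O)C8 | intermediate
19 | C7 carboxylic acid from 18 (6β-CO2H) | C[Si](C)(C)CCOC(=O)OCC#C[C@@H](O[Si](c1ccccc1)(c1ccccc1)C(C)(C)C)C[C@H]5[C@@]67C=C[C@H](O)[C@@](C)(C(=O)O6)[C@H]7[C@H](C(=O)O)C58CC(=O)C8 | intermediate
20 | 3β-O-TBS ether, C7 TBS ester of 19 | C[Si](C)(C)CCOC(=O)OCC#C[C@@H](O[Si](c1ccccc1)(c1ccccc1)C(C)(C)C)C[C@H]5[C@@]67C=C[C@H](O[Si](C)(C)C(C)(C)C)[C@@](C)(C(=O)O6)[C@H]7[C@H](C(=O)O[Si](C)(C)C(C)(C)C)C58CC(=O)C8 | intermediate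
21 | allene isomer of 20: chain CH2–(12S)-CH(OTBDPS)–C13(OCO2CH2CH2SiMe3)=C16=C17H2 | C=C=C(OC(=O)OCC[Si](C)(C)C)[C@@H](O[Si](c1ccccc1)(c1ccccc1)C(C)(C)C)C[C@H]5[C@@]67C=C[C@H](O[Si](C)(C)C(C)(C)C)[C@@](C)(C(=O)O6)[C@H]7[C@H](C(=O)O[Si](C)(C)C(C)(C)C)C58CC(=O)C8 | intermediate
22 | 12α-hydroxygibberellic acid protected as 3-O-TBS, 12-O-TBDPS, 13-O-[2-(trimethylsilyl)ethoxycarbonyl], C7 TBS ester | C=C1C[C@]23C[C@@]1(OC(=O)OCC[Si](C)(C)C)[C@@H](O[Si](c4ccccc4)(c4ccccc4)C(C)(C)C)C[C@H]2[C@@]12C=C[C@H](O[Si](C)(C)C(C)(C)C)[C@@](C)(C(=O)O1)[C@H]2[C@@H]3C(=O)O[Si](C)(C)C(C)(C)C | intermediate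
23 | 12α-hydroxygibberellic acid (the target gibberellin) | C=C1C[C@]23C[C@@]1(O)[C@@H](O)C[C@H]2[C@@]12C=C[C@H](O)[C@@](C)(C(=O)O1)[C@H]2[C@@H]3C(=O)O | target

**Total step count:** 16. **Longest linear sequence:** 16 steps (1 → 23); 3, 5 and 9 are bought.

**Steps most likely to fail**

Step 15 (proposed new method). Possible failures: reductive elimination from the rhodacyclobutane to the spiro-cyclopropane may outrun allene insertion; insertion may precede decarbonylation; rhodium may ionise the allylic lactone; the axial 12α-silyloxy group may slow the desired closure. The fallback uses known chemistry and builds ring D from the cyclobutanone carbonyl carbon instead (C13–C16 and C14–C13 bonds). It sets out from 20 and returns at 23. SmI2/HMPA/t-BuOH (THF, −78 °C) generates the cyclobutanone ketyl, which adds to C13 of the alkyne and expels the carbonate, giving the bridged 1-allenylcyclobutanol acid F1 (the silyl ester is lost on aqueous work-up). Ozonolysis (CH2Cl2/MeOH, pyridine, −78 °C; Me2S) cleaves the electron-rich allene to the 1-acylcyclobutanol (α-ketol) F2. Catalytic base (KOt-Bu, toluene) triggers the strain-driven α-ketol rearrangement, in which the α methylene should migrate from the carbinol carbon to C13, giving the 13-hydroxy-16-oxo-17-nor compound F3. Wittig methylenation (Ph3P=CH2 from the phosphonium bromide and KOt-Bu, THF) gives the 16-methylene acid F4, and the conditions of step 16 then give 23.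

Step 2. Possible failures: C–C bond formation at the fully substituted nucleophilic carbon may be slow, so hydrolysis of the ketene acetal takes over; facial discrimination may be poor. The fallback sets out from 3 (with 2) and returns at 4. NaBH4 (MeOH, 0 °C) reduces 3 to (E)-3-(furan-2-yl)prop-2-en-1-ol F5, and methyl chloroformate/pyridine gives the allyl methyl carbonate F6. Iridium-catalysed branched-selective enantioselective allylic alkylation of 2 with F6 ([Ir(cod)Cl]2, chiral phosphoramidite, ZnF2 activation, THF) gives the (R)-vinyl ester F7. 9-BBN, then NaBO3, gives the primary alcohol F8, and DMP oxidation returns 4.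

Step 11. Possible failures: direct SN2 displacement at C3 instead of the SN2′ path (which would end in the transposed 1β-alcohol); opening of the allylic lactone by the selenide. The fallback sets out from 16 and returns at 18. Mitsunobu inversion (4-nitrobenzoic acid, PPh3, DIAD, toluene) gives the 3β-(4-nitrobenzoate) F9, and mild methanolysis (NaN3, MeOH, 40 °C) gives 18.

**Further compounds**
F1 | step 15 | bridged 1-allenylcyclobutanol acid: C13(=C16=C17H2) bonded to the former cyclobutanone carbon (now a tertiary cyclobutanol, cis-bridged to C8); 3β-OTBS, 12α-OTBDPS, 19,10α-lactone, 7-CO2H | C=C=C1[C@@H](O[Si](c6ccccc6)(c6ccccc6)C(C)(C)C)C[C@H]2[C@@]34C=C[C@H](O[Si](C)(C)C(C)(C)C)[C@@](C)(C(=O)O3)[C@H]4[C@H](C(=O)O)[C@@]25C[C@]1(O)C5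
F2 | step 15 | α-ketol: 13-ketone bonded to the bridged cyclobutanol carbon, other groups as in F1 | O=C1[C@@H](O[Si](c6ccccc6)(c6ccccc6)C(C)(C)C)C[C@H]2[C@@]34C=C[C@H](O[Si](C)(C)C(C)(C)C)[C@@](C)(C(=O)O3)[C@H]4[C@H](C(=O)O)[C@@]25C[C@]1(O)C5
F3 | step 15 | 3-O-TBS, 12-O-TBDPS 16-oxo-17-nor analogue of the target (13-OH and C7 acid free) | O=C1C[C@]23C[C@@]1(O)[C@@H](O[Si](c4ccccc4)(c4ccccc4)C(C)(C)C)C[C@H]2[C@@]12C=C[C@H](O[Si](C)(C)C(C)(C)C)[C@@](C)(C(=O)O1)[C@H]2[C@@H]3C(=O)O
F4 | step 15 | 3-O-TBS, 12-O-TBDPS ether of 12α-hydroxygibberellic acid | C=C1C[C@]23C[C@@]1(O)[C@@H](O[Si](c4ccccc4)(c4ccccc4)C(C)(C)C)C[C@H]2[C@@]12C=C[C@H](O[Si](C)(C)C(C)(C)C)[C@@](C)(C(=O)O1)[C@H]2[C@@H]3C(=O)O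
F5 | step 2 | (E)-3-(furan-2-yl)prop-2-en-1-ol | OC/C=C/c1ccco1
F6 | step 2 | (E)-3-(furan-2-yl)prop-2-en-1-yl methyl carbonate | COC(=O)OC/C=C/c1ccco1
F7 | step 2 | methyl 1-[(1R)-1-(furan-2-yl)prop-2-en-1-yl]-3,3-dimethoxycyclobutane-1-carboxylate | COC(=O)C1([C@@H](C=C)c2ccco2)CC(OC)(OC)C1
F8 | step 2 | methyl 1-[(1R)-1-(furan-2-yl)-3-hydroxypropyl]-3,3-dimethoxycyclobutane-1-carboxylate | COC(=O)C1([C@@H](CCO)c2ccco2)CC(OC)(OC)C1
F9 | step 11 | 3β-(4-nitrobenzoyloxy) analogue of 18 | C[Si](C)(C)CCOC(=O)OCC#C[C@@H](O[Si](c1ccccc1)(c1ccccc1)C(C)(C)C)C[C@H]5[C@@]67C=C[C@H](OC(=O)c1ccc(cc1)[N+](=O)[O-])[C@@](C)(C(=O)O6)[C@H]7[C@H](C=O)C58CC(=O)C8
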